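**Strategy**

Everything rests on opening ring B (the 2,4-dibromophenoxy ring) at two adjacent bonds, the ether bond O–C1' and the bond C2'–Br. Ring B carries oxygen on C1' and bromine on the neighbouring C2', with a further bromine on C4': the pattern left when a nucleophile and an electrophile add across 4-bromobenzyne. In one operation the aryne, released from its ortho-silylaryl triflate, should accept the potassium salt of 2-bromo-6-methoxyphenol (future ring A, second oxygen masked as methyl ether) at C1' and a bromine from 1,2-dibromotetrachloroethane at C2'. O-Demethylation and dibromination ortho and para to the freed hydroxyl (C6 and C4 of ring A) then complete the target.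

Key step: step 3

Remark on the chemistry: the target, 3,4,6-tribromo-2-(2,4-dibromophenoxy)phenol, has no stereocentre and its diaryl ether bonds rotate freely, so it is achiral and no stereocontrol is needed. Ring A is numbered from the hydroxyl carbon (C1) and ring B from the ether carbon (C1'). The structures were checked and are mutually consistent. 4-Bromo-2-iodophenol (assumed to be a catalogue compound) is chosen as starting material so that the halogen–metal exchange is decided by the kind of halogen and not only by its position.

**Route**

Step 1
Reactants: 1 4-bromo-2-iodophenol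
Product: 2 (4-bromo-2-iodophenoxy)trimethylsilane
Conditions: HMDS, THF, 65 °C; evaporate, use crude
Reagents that add atoms: hexamethyldisilazane, C[Si](C)(C)N[Si](C)(C)C
Why: O-silylation of the acidic phenol by silyl transfer from the disilazane is driven by loss of ammonia and touches neither carbon–halogen bond.

Step 2
Reactants: 2 (4-bromo-2-iodophenoxy)trimethylsilane
Product: 5 4-bromo-2-(trimethylsilyl)phenyl trifluoromethanesulfonate, via 5-bromo-2-(trimethylsilyloxy)phenyllithium 3 (not isolated), via lithium 4-bromo-2-(trimethylsilyl)phenoxide 4 (not isolated)
Conditions: n-BuLi (1.05 equiv), THF, −78 °C; then Tf2O, −78 °C → rt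
Reagents that add atoms: trifluoromethanesulfonic anhydride, O=S(=O)(OS(=O)(=O)C(F)(F)F)C(F)(F)F
Why: Iodine–lithium exchange is much faster than bromine–lithium exchange, so only C2 is metalated; the ortho-lithio silyl ether then undergoes the 1,3 O-to-C silyl shift (retro-Brook rearrangement) and the lithium phenoxide so formed is O-sulfonylated by triflic anhydride.

Step 3
Reactants: 6 2-bromo-6-methoxyphenol; 5 4-bromo-2-(trimethylsilyl)phenyl trifluoromethanesulfonate; 7 1,2-dibromotetrachloroethane
Product: 11 1-bromo-2-(2,4-dibromophenoxy)-3-methoxybenzene, via potassium 2-bromo-6-methoxyphenoxide 8 (not isolated), via 4-bromobenzyne 9 (not isolated), via 2-aryloxy-5-bromophenylpotassium 10 (not isolated)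
Conditions: KH (1.0 equiv to 6), THF, 0 °C; then KF, 18-crown-6, slow co-addition of 5 and excess 7, THF, 0 °C → rt
Reagents that add atoms: 1,2-dibromotetrachloroethane, BrC(Cl)(Cl)C(Cl)(Cl)Br
Why: Proposed new method: fluoride attacks the silicon of 5 and the aryl anion expels triflate to give 4-bromobenzyne 9; phenoxide 8 adds to the strained triple bond at C1' to give aryl anion 10 at C2', which attacks a bromine of 7 in a halophilic substitution that fragments the donor to tetrachloroethene and bromide. The closest known reaction types are the fluoride-mediated O-arylation of phenols by silylaryl triflates, in which the anion is simply protonated, and three-component aryne couplings in which a sulfur or nitrogen nucleophile adds and the aryl anion is trapped by a halogen donor or a carbon electrophile. No ring is closed and no stereocentre is formed. The step needs attack at the aryne carbon para to the C4' bromine, which the inductive pull of that bromine should favour only modestly because it places the charge on the nearer C2'; the 2,5-dibromophenoxy regioisomer is therefore expected as a by-product to be removed by chromatography or crystallisation. It also needs bromine transfer to outrun protonation, which is secured by a phenoxide preformed with potassium hydride (only hydrogen leaves), an ethereal solvent without acidic C–H bonds, and an excess of 7 dosed together with 5 so that the donor does not stand long with the phenoxide. No transition metal is present, so the C–Br bonds are not at risk, and the methyl ether leaves only one oxygen free to be arylated.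

Step 4
Reactants: 11 1-bromo-2-(2,4-dibromophenoxy)-3-methoxybenzene
Product: 12 3-bromo-2-(2,4-dibromophenoxy)phenol
Conditions: BBr3, CH2Cl2, −78 °C → rt; H2O
Reagents that add atoms: none
Why: Lewis-acid ether cleavage: boron tribromide binds the methoxy oxygen and bromide removes the methyl group by SN2, while the diaryl ether and the aryl bromides are inert.

Step 5
Reactants: 12 3-bromo-2-(2,4-dibromophenoxy)phenol
Product: 13 3,4,6-tribromo-2-(2,4-dibromophenoxy)phenol
Conditions: Br2 (2.05 equiv), AcOH, rt
Reagents that add atoms: bromine, BrBr
Why: Electrophilic aromatic bromination: the free hydroxyl is the strongest activator present and its only open ortho and para positions (C6 and C4 of ring A) should take the two bromines, while C5 and ring B are deactivated.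

**Compound list**

1 | 4-bromo-2-iodophenol | Oc1ccc(Br)cc1I | starting material
2 | (4-bromo-2-iodophenoxy)trimethylsilane | C[Si](C)(C)Oc1ccc(Br)cc1I | intermediate
3 | 5-bromo-2-(trimethylsilyloxy)phenyllithium | [Li]c1cc(Br)ccc1O[Si](C)(C)C | intermediate (not isolated)
4 | lithium 4-bromo-2-(trimethylsilyl)phenoxide | [Li+].[O-]c1ccc(Br)cc1[Si](C)(C)C | intermediate (not isolated)
5 | 4-bromo-2-(trimethylsilyl)phenyl trifluoromethanesulfonate | C[Si](C)(C)c1cc(Br)ccc1OS(=O)(=O)C(F)(F)F | intermediate
6 | 2-bromo-6-methoxyphenol | COc1cccc(Br)c1O | starting material
7 | 1,2-dibromotetrachloroethane | BrC(Cl)(Cl)C(Cl)(Cl)Br | starting material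
8 | potassium 2-bromo-6-methoxyphenoxide | [K+].COc1cccc(Br)c1[O-] | intermediate (not isolated)
9 | 4-bromobenzyne (4-bromo-1,2-didehydrobenzene) | BrC1=CC#CC=C1 | intermediate (not isolated)
10 | potassium 5-bromo-2-(2-bromo-6-methoxyphenoxy)phenyl anion (2-aryloxy-5-bromophenylpotassium) | [K+].COc1cccc(Br)c1Oc1ccc(Br)c[c-]1 | intermediate (not isolated)
11 | 1-bromo-2-(2,4-dibromophenoxy)-3-methoxybenzene | COc1cccc(Br)c1Oc1ccc(Br)cc1Br | intermediate
12 | 3-bromo-2-(2,4-dibromophenoxy)phenol | Oc1cccc(Br)c1Oc1ccc(Br)cc1Br | intermediate
13 | 3,4,6-tribromo-2-(2,4-dibromophenoxy)phenol | Oc1c(Br)cc(Br)c(Br)c1Oc1ccc(Br)cc1Br | target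

**Step count**

Total steps: 5. Longest linear sequence: 5 steps (1 → 2 → 5 → 11 → 12 → 13).

**Steps most likely to fail**

Step 3. Several processes could defeat it:
- phenoxide attack at the aryne carbon meta to the bromine, which would erode regiocontrol;
- protonation of the aryl anion before bromine transfer;
- ring bromination of the phenoxide by the donor;
- competing addition of fluoride to the aryne.

The fallback uses known chemistry and fixes the regiochemistry in the electrophile. It sets out from 6. Nucleophilic aromatic substitution on purchased 4-bromo-1-fluoro-2-nitrobenzene (K2CO3, DMF, 80 °C) should give 1-bromo-2-(4-bromo-2-nitrophenoxy)-3-methoxybenzene F1. Reduction of the nitro group with iron and ammonium chloride in aqueous ethanol, which spares aryl bromides, should give 5-bromo-2-(2-bromo-6-methoxyphenoxy)aniline F2. Diazotisation (NaNO2, aqueous HBr, 0 °C) to 5-bromo-2-(2-bromo-6-methoxyphenoxy)benzenediazonium bromide F3 and Sandmeyer bromination with CuBr return the route to 11. Both ortho positions of ring A are substituted, which blocks radical closure to a dibenzofuran.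

Step 2. Competing exchange at the C4 bromine, incomplete silyl migration, or hydrolysis of the moisture-sensitive silyl ether before metalation would lower the supply of the aryne precursor. The fallback replaces lithium and the intramolecular silyl shift by magnesium and intermolecular C-silylation. It sets out from 1. Deprotonation with MeMgCl and LiCl (THF, −20 °C) gives chloromagnesium 4-bromo-2-iodophenoxide F4. Iodine–magnesium exchange with i-PrMgCl gives the C,O-dimagnesiated arene chloromagnesium 4-bromo-2-(chloromagnesio)phenoxide F5. Excess TMSCl with warming gives [5-bromo-2-(trimethylsilyloxy)phenyl]trimethylsilane F6. Methanolysis of the O–Si bond (K2CO3, MeOH) gives 4-bromo-2-(trimethylsilyl)phenol F7, which is purified and triflated (Tf2O, pyridine, CH2Cl2, 0 °C) to return at 5.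

Step 5. Over- or under-bromination, or attack on ring B, could give a mixture of congeners that is hard to separate. The fallback introduces the two bromines in two separately controlled operations. It sets out from 12. Para-selective monobromination with tetrabutylammonium tribromide (CH2Cl2/MeOH, rt) should give 3,4-dibromo-2-(2,4-dibromophenoxy)phenol F8, which is purified. Ortho-selective bromination with N-bromosuccinimide and catalytic diisopropylamine (CH2Cl2, 0 °C) then returns at 13.

**Further compounds**

F1 | step 3 | 1-bromo-2-(4-bromo-2-nitrophenoxy)-3-methoxybenzene | COc1cccc(Br)c1Oc1ccc(Br)cc1[N+](=O)[O-]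
F2 | step 3 | 5-bromo-2-(2-bromo-6-methoxyphenoxy)aniline | COc1cccc(Br)c1Oc1ccc(Br)cc1N
F3 | step 3 | 5-bromo-2-(2-bromo-6-methoxyphenoxy)benzenediazonium bromide | COc1cccc(Br)c1Oc1ccc(Br)cc1[N+]#N.[Br-]
F4 | step 2 | chloromagnesium 4-bromo-2-iodophenoxide | Cl[Mg]Oc1ccc(Br)cc1I
F5 | step 2 | chloromagnesium 4-bromo-2-(chloromagnesio)phenoxide | Cl[Mg]Oc1ccc(Br)cc1[Mg]Cl
F6 | step 2 | [5-bromo-2-(trimethylsilyloxy)phenyl]trimethylsilane | C[Si](C)(C)Oc1ccc(Br)cc1[Si](C)(C)C
F7 | step 2 | 4-bromo-2-(trimethylsilyl)phenol | C[Si](C)(C)c1cc(Br)ccc1O
F8 | step 5 | 3,4-dibromo-2-(2,4-dibromophenoxy)phenol | Oc1ccc(Br)c(Br)c1Oc1ccc(Br)cc1Br
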